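The target is cut at O1–C8a of the pyran ring (ring C). C3 carries two CH2 arms, C2 and the carbon that will become C1′ of the quinone (ring B), and these are identical in an acyclic 2-benzylpropane-1,3-diol. A copper-catalysed asymmetric intramolecular O-arylation of that diol onto the brominated carbon of ring A therefore closes ring C and sets the C3 stereocentre in one operation. The precursor is a fully substituted ring A (bromide, methoxy, prenyl, MOM-protected phenol) bearing the prochiral diol. The leftover hydroxymethyl group is afterwards turned into an alkyne and grown into the hydroxyquinone by squarate ring expansion.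

Key step: step 10

Remark: chroman numbering is used (O1, C2, C3, C4, C4a, C5 to C8, C8a; quinone carbons primed); which antipode of the copper ligand gives the 3R alcohol is not assumed and is to be settled in the first run, the route being written for the 3R series.

Step 1
Reactants: 1 5-bromoresorcinol
Product: 3 2-bromo-4,6-dihydroxybenzaldehyde, via aryl iminium chloride 2 (not isolated)
Conditions: POCl3 (1.2 equiv), DMF (1.5 equiv), MeCN, 0 °C to rt; then H2O, 50 °C
Reagents that add atoms: N,N-dimethylformamide CN(C)C=O; water O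
Why: Vilsmeier–Haack formylation of the resorcinol should go para to one hydroxyl and ortho to the other (two equivalent sites, each next to bromine) and not between the hydroxyls, and aqueous hydrolysis of the iminium salt then releases the aldehyde.

Step 2
Reactants: 3 2-bromo-4,6-dihydroxybenzaldehyde
Product: 4 2-bromo-6-hydroxy-4-(methoxymethoxy)benzaldehyde
Conditions: MOMCl (1.05 equiv), iPr2NEt (1.2 equiv), CH2Cl2, 0 °C
Reagents that add atoms: chloromethyl methyl ether COCCl
Why: O-alkylation (Williamson-type acetal formation) should take the para hydroxyl selectively, since it is the more acidic and unhindered one while the ortho hydroxyl is held in a hydrogen bond to the aldehyde.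

Step 3
Reactants: 5 2-methylbut-3-en-2-ol
Product: 7 methyl 2-methylbut-3-en-2-yl carbonate, via lithium 2-methylbut-3-en-2-olate 6 (not isolated)
Conditions: n-BuLi (1.0 equiv), THF, 0 °C; then ClCO2Me, 0 °C to rt
Reagents that add atoms: methyl chloroformate COC(=O)Cl
Why: Acylation of the lithium alkoxide by a chloroformate is the standard way to a tertiary allylic carbonate, which amine-mediated acylation of the hindered alcohol reaches only sluggishly.

Step 4
Reactants: 4 2-bromo-6-hydroxy-4-(methoxymethoxy)benzaldehyde; 7 methyl 2-methylbut-3-en-2-yl carbonate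
Product: 8 2-bromo-4-(methoxymethoxy)-6-[(2-methylbut-3-en-2-yl)oxy]benzaldehyde
Conditions: Pd(PPh3)4 (2 mol %), THF, 0 °C
Reagents that add atoms: none
Why: Tsuji–Trost O-allylation, in which zerovalent palladium ionises the tertiary allylic carbonate far faster than it inserts into the aryl bromide at 0 °C, the released methoxide deprotonates the phenol, and the phenoxide should attack the more substituted terminus of the 1,1-dimethylallyl palladium cation to give the tertiary ether as the kinetic product.

Step 5
Reactants: 8 2-bromo-4-(methoxymethoxy)-6-[(2-methylbut-3-en-2-yl)oxy]benzaldehyde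
Product: 9 2-bromo-6-hydroxy-4-(methoxymethoxy)-5-(3-methylbut-2-en-1-yl)benzaldehyde
Conditions: Eu(fod)3 (10 mol %; fod = 6,6,7,7,8,8,8-heptafluoro-2,2-dimethyloctane-3,5-dionate), CHCl3, 50 °C
Reagents that add atoms: none
Why: Aromatic Claisen rearrangement ([3,3]-sigmatropic shift, then tautomerisation) accelerated by the Lewis acid, in which the other ortho carbon is blocked by the formyl group so that the allyl unit should end up only on the carbon between the two oxygens, the allylic transposition turning the tertiary ether into the linear prenyl group.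

Step 6
Reactants: 9 2-bromo-6-hydroxy-4-(methoxymethoxy)-5-(3-methylbut-2-en-1-yl)benzaldehyde
Product: 10 2-bromo-6-methoxy-4-(methoxymethoxy)-5-(3-methylbut-2-en-1-yl)benzaldehyde
Conditions: MeI, K2CO3, DMF, rt
Reagents that add atoms: iodomethane CI
Why: Williamson methylation of the only remaining acidic site, the polar aprotic solvent compensating for the low nucleophilicity of the flanked, hydrogen-bonded phenoxide.

Step 7
Reactants: 10 2-bromo-6-methoxy-4-(methoxymethoxy)-5-(3-methylbut-2-en-1-yl)benzaldehyde; 11 diethyl malonate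
Product: 12 diethyl 2-{[2-bromo-6-methoxy-4-(methoxymethoxy)-5-(3-methylbut-2-en-1-yl)phenyl]methylidene}propanedioate
Conditions: piperidine (0.2 equiv), AcOH (0.2 equiv), PhMe, reflux, Dean–Stark
Reagents that add atoms: none
Why: Knoevenagel condensation through the piperidine-derived iminium ion with azeotropic removal of water, which should drive even this di-ortho-substituted, non-enolisable aldehyde to the arylidene malonate.

Step 8
Reactants: 12 diethyl 2-{[2-bromo-6-methoxy-4-(methoxymethoxy)-5-(3-methylbut-2-en-1-yl)phenyl]methylidene}propanedioate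
Product: 13 diethyl 2-{[2-bromo-6-methoxy-4-(methoxymethoxy)-5-(3-methylbut-2-en-1-yl)phenyl]methyl}propanedioate
Conditions: NaBH4, EtOH, 0 °C
Reagents that add atoms: none
Why: Conjugate hydride reduction of a doubly activated alkylidene malonate, which at 0 °C should leave the esters, the aryl bromide and the isolated prenyl alkene untouched.

Step 9
Reactants: 13 diethyl 2-{[2-bromo-6-methoxy-4-(methoxymethoxy)-5-(3-methylbut-2-en-1-yl)phenyl]methyl}propanedioate
Product: 14 2-{[2-bromo-6-methoxy-4-(methoxymethoxy)-5-(3-methylbut-2-en-1-yl)phenyl]methyl}propane-1,3-diol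
Conditions: LiAlH4, THF, 0 °C to rt; then aq. potassium sodium tartrate
Reagents that add atoms: none
Why: LiAlH4 reduction of both esters to primary alcohols, the aryl bromide (unlike an iodide), the acetal and the trisubstituted alkene being inert at or below room temperature, gives a diol without a stereocentre because its two hydroxymethyl arms are identical.

Step 10
Reactants: 14 2-{[2-bromo-6-methoxy-4-(methoxymethoxy)-5-(3-methylbut-2-en-1-yl)phenyl]methyl}propane-1,3-diol
Product: 15 [(3R)-5-methoxy-7-(methoxymethoxy)-6-(3-methylbut-2-en-1-yl)-3,4-dihydro-2H-chromen-3-yl]methanol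
Conditions: CuI (10 mol %), enantiopure trans-N,N′-dimethylcyclohexane-1,2-diamine (20 mol %, the antipode giving 3R), Cs2CO3 (2 equiv), MeCN, 40–60 °C, argon
Reagents that add atoms: none
Why: Deprotonation gives a diamine-ligated monovalent copper alkoxide on one hydroxymethyl arm, which activates the aryl bromide by oxidative addition to an aryl trivalent copper alkoxide and then forms the O1–C8a bond by carbon–oxygen reductive elimination. The closest known reaction is the copper/chiral diamine catalysed enantioselective desymmetrising intramolecular Ullmann etherification of 2-(2-halobenzyl)propane-1,3-diols to (chroman-3-yl)methanols. Ring C closes in a six-membered mode with the breaking C–Br bond outside the new ring (formally 6-exo); either arm gives the same ring size and no other ring is within reach. C3 becomes a stereocentre under catalyst control, because the chiral diamine on copper decides which of the two enantiotopic CH2OH groups is engaged. The step needs enantiotopic-group selection and chemoselective intramolecular alkoxide arylation; the single aryl halide, the masked O7 phenol (no competing phenoxide) and the inert prenyl and acetal groups secure the latter, and the product cannot react again because the halide is consumed.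

Step 11
Reactants: 15 [(3R)-5-methoxy-7-(methoxymethoxy)-6-(3-methylbut-2-en-1-yl)-3,4-dihydro-2H-chromen-3-yl]methanol
Product: 16 (3S)-5-methoxy-7-(methoxymethoxy)-6-(3-methylbut-2-en-1-yl)-3,4-dihydro-2H-chromene-3-carbaldehyde
Conditions: Dess–Martin periodinane, CH2Cl2, 0 °C to rt; used without chromatography
Reagents that add atoms: none
Why: Dess–Martin oxidation stops at the aldehyde and runs without base, so that C3, now α to a carbonyl and β to the ring aryloxy oxygen, should neither epimerise nor suffer elimination (the descriptor becomes S only because the CIP priorities change).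

Step 12
Reactants: 16 (3S)-5-methoxy-7-(methoxymethoxy)-6-(3-methylbut-2-en-1-yl)-3,4-dihydro-2H-chromene-3-carbaldehyde
Product: 17 (3R)-3-(2,2-dibromoethenyl)-5-methoxy-7-(methoxymethoxy)-6-(3-methylbut-2-en-1-yl)-3,4-dihydro-2H-chromene
Conditions: CBr4 (2 equiv), PPh3 (2 equiv), Zn dust (2 equiv), CH2Cl2, rt (ylide pre-formed); then 16, 0 °C to rt
Reagents that add atoms: carbon tetrabromide BrC(Br)(Br)Br
Why: First stage of the Corey–Fuchs alkyne synthesis, a Wittig-type olefination by Ph3P=CBr2 generated with zinc under neutral conditions, preferred to a base-mediated diazophosphonate homologation so that the α-stereocentre of the aldehyde never meets carbonate in methanol.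

Step 13
Reactants: 18 di-tert-butyl squarate
Product: 20 3-tert-butoxy-4-(prop-2-en-1-yl)cyclobut-3-ene-1,2-dione, via bromomagnesium alkoxide adduct 19 (not isolated)
Conditions: allylMgBr (1.05 equiv), THF, −78 °C; then (CF3CO)2O, −78 to 0 °C; aq. NaHCO3
Reagents that add atoms: allylmagnesium bromide C=CC[Mg]Br
Why: 1,2-Addition of the Grignard reagent to one squarate carbonyl, then O-trifluoroacetylation, ionisation and loss of a tert-butyl group from the resulting oxocarbenium ion, is the established transposition of squarate adducts to 3-alkoxy-4-alkylcyclobutenediones; allyl is used because prenyl organometallics would attack through their tertiary terminus.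

Step 14
Reactants: 20 3-tert-butoxy-4-(prop-2-en-1-yl)cyclobut-3-ene-1,2-dione
Product: 21 3-tert-butoxy-4-(3-methylbut-2-en-1-yl)cyclobut-3-ene-1,2-dione
Conditions: second-generation Grubbs catalyst (H2IMes)(PCy3)Cl2Ru=CHPh (5 mol %), 2-methylbut-2-ene/CH2Cl2, 40 °C
Reagents that add atoms: 2-methylbut-2-ene CC=C(C)C
Why: Olefin cross-metathesis of a terminal allyl group with a large excess of 2-methylbut-2-ene is the standard allyl-to-prenyl conversion, and the tetrasubstituted, electron-poor ring alkene should not take part.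

Step 15
Reactants: 17 (3R)-3-(2,2-dibromoethenyl)-5-methoxy-7-(methoxymethoxy)-6-(3-methylbut-2-en-1-yl)-3,4-dihydro-2H-chromene; 21 3-tert-butoxy-4-(3-methylbut-2-en-1-yl)cyclobut-3-ene-1,2-dione
Product: 23 3-tert-butoxy-4-hydroxy-4-{[(3R)-5-methoxy-7-(methoxymethoxy)-6-(3-methylbut-2-en-1-yl)-3,4-dihydro-2H-chromen-3-yl]ethynyl}-2-(3-methylbut-2-en-1-yl)cyclobut-2-en-1-one (both epimers at the carbinol carbon), via lithium acetylide 22 (not isolated)
Conditions: n-BuLi (2.05 equiv), THF, −78 °C; then 21 (1.2 equiv), −78 °C; aq. NH4Cl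
Reagents that add atoms: none
Why: The second stage of the Corey–Fuchs sequence (bromine–lithium exchange, elimination with 1,2-shift, deprotonation) gives the lithium acetylide, which at −78 °C should add 1,2 to the more electrophilic carbonyl of 21, the one next to the tert-butoxy-bearing carbon (the other is deactivated as a vinylogous ester), and the mixture of epimers at the new carbinol carbon is inconsequential because that carbon becomes a quinone carbonyl.

Step 16
Reactants: 23 3-tert-butoxy-4-hydroxy-4-{[(3R)-5-methoxy-7-(methoxymethoxy)-6-(3-methylbut-2-en-1-yl)-3,4-dihydro-2H-chromen-3-yl]ethynyl}-2-(3-methylbut-2-en-1-yl)cyclobut-2-en-1-one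
Product: 24 2-tert-butoxy-5-[(3R)-5-methoxy-7-(methoxymethoxy)-6-(3-methylbut-2-en-1-yl)-3,4-dihydro-2H-chromen-3-yl]-3-(3-methylbut-2-en-1-yl)cyclohexa-2,5-diene-1,4-dione
Conditions: PhMe (degassed), 110 °C
Reagents that add atoms: none
Why: Moore rearrangement, in which thermal electrocyclic opening of the cyclobutenone (hydroxyl rotating outward) to an alkynyl vinylketene, closure of the ketene carbon onto the far alkyne carbon to a six-membered diradical and hydrogen transfer from the hydroxyl should give the 1,4-benzoquinone with the former chroman-bound alkyne carbon as C1′, the alkyl-substituted alkyne favouring the six-membered closure and C3 staying untouched.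

Step 17
Reactants: 24 2-tert-butoxy-5-[(3R)-5-methoxy-7-(methoxymethoxy)-6-(3-methylbut-2-en-1-yl)-3,4-dihydro-2H-chromen-3-yl]-3-(3-methylbut-2-en-1-yl)cyclohexa-2,5-diene-1,4-dione
Product: 25 2-hydroxy-5-[(3R)-7-hydroxy-5-methoxy-6-(3-methylbut-2-en-1-yl)-3,4-dihydro-2H-chromen-3-yl]-3-(3-methylbut-2-en-1-yl)cyclohexa-2,5-diene-1,4-dione (CNP0148998.1)
Conditions: TFA/CH2Cl2 (1:4), H2O (5 equiv), 0 °C to rt, stopped as soon as the acetal is gone
Reagents that add atoms: none
Why: Acidolysis, in which the tert-butyl vinylogous ester should lose 2-methylpropene within minutes and the methoxymethyl acetal is hydrolysed in the same pot, trifluoroacetate being too poor a nucleophile to add to the quinone, while low temperature, dilution and short contact are meant to keep either prenyl group from closing onto its neighbouring hydroxyl.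

Compound list
1 | 5-bromoresorcinol (5-bromobenzene-1,3-diol) | Oc1cc(O)cc(Br)c1 | starting material
2 | [(2-bromo-4,6-dihydroxyphenyl)methylidene]dimethylammonium chloride | C[N+](C)=Cc1c(O)cc(O)cc1Br.[Cl-] | intermediate
3 | 2-bromo-4,6-dihydroxybenzaldehyde | O=Cc1c(Br)cc(O)cc1O | intermediate
4 | 2-bromo-6-hydroxy-4-(methoxymethoxy)benzaldehyde | COCOc1cc(O)c(C=O)c(Br)c1 | intermediate
5 | 2-methylbut-3-en-2-ol | C=CC(C)(C)O | starting material
6 | lithium 2-methylbut-3-en-2-olate | C=CC(C)(C)[O-].[Li+] | intermediate
7 | methyl 2-methylbut-3-en-2-yl carbonate | C=CC(C)(C)OC(=O)OC | intermediate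
8 | 2-bromo-4-(methoxymethoxy)-6-[(2-methylbut-3-en-2-yl)oxy]benzaldehyde | COCOc1cc(OC(C)(C)C=C)c(C=O)c(Br)c1 | intermediate
9 | 2-bromo-6-hydroxy-4-(methoxymethoxy)-5-(3-methylbut-2-en-1-yl)benzaldehyde | COCOc1cc(Br)c(C=O)c(O)c1CC=C(C)C | intermediate
10 | 2-bromo-6-methoxy-4-(methoxymethoxy)-5-(3-methylbut-2-en-1-yl)benzaldehyde | COCOc1cc(Br)c(C=O)c(OC)c1CC=C(C)C | intermediate
11 | diethyl malonate | CCOC(=O)CC(=O)OCC | starting material
12 | diethyl 2-{[2-bromo-6-methoxy-4-(methoxymethoxy)-5-(3-methylbut-2-en-1-yl)phenyl]methylidene}propanedioate | CCOC(=O)C(=Cc1c(Br)cc(OCOC)c(CC=C(C)C)c1OC)C(=O)OCC | intermediate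
13 | diethyl 2-{[2-bromo-6-methoxy-4-(methoxymethoxy)-5-(3-methylbut-2-en-1-yl)phenyl]methyl}propanedioate | CCOC(=O)C(Cc1c(Br)cc(OCOC)c(CC=C(C)C)c1OC)C(=O)OCC | intermediate
14 | 2-{[2-bromo-6-methoxy-4-(methoxymethoxy)-5-(3-methylbut-2-en-1-yl)phenyl]methyl}propane-1,3-diol (prochiral) | COc1c(CC=C(C)C)c(OCOC)cc(Br)c1CC(CO)CO | intermediate
15 | [(3R)-5-methoxy-7-(methoxymethoxy)-6-(3-methylbut-2-en-1-yl)-3,4-dihydro-2H-chromen-3-yl]methanol | COc1c(CC=C(C)C)c(OCOC)cc2c1C[C@H](CO)CO2 | intermediate
16 | (3S)-5-methoxy-7-(methoxymethoxy)-6-(3-methylbut-2-en-1-yl)-3,4-dihydro-2H-chromene-3-carbaldehyde | COc1c(CC=C(C)C)c(OCOC)cc2c1C[C@H](C=O)CO2 | intermediate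
17 | (3R)-3-(2,2-dibromoethenyl)-5-methoxy-7-(methoxymethoxy)-6-(3-methylbut-2-en-1-yl)-3,4-dihydro-2H-chromene | COc1c(CC=C(C)C)c(OCOC)cc2c1C[C@H](C=C(Br)Br)CO2 | intermediate
18 | di-tert-butyl squarate (3,4-di-tert-butoxycyclobut-3-ene-1,2-dione) | CC(C)(C)OC1=C(OC(C)(C)C)C(=O)C1=O | starting material
19 | bromomagnesium 2,3-di-tert-butoxy-4-oxo-1-(prop-2-en-1-yl)cyclobut-2-en-1-olate | C=CCC1([O-])C(OC(C)(C)C)=C(OC(C)(C)C)C1=O.[Mg+2].[Br-] | intermediate
20 | 3-tert-butoxy-4-(prop-2-en-1-yl)cyclobut-3-ene-1,2-dione | C=CCC1=C(OC(C)(C)C)C(=O)C1=O | intermediate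
21 | 3-tert-butoxy-4-(3-methylbut-2-en-1-yl)cyclobut-3-ene-1,2-dione | CC(C)=CCC1=C(OC(C)(C)C)C(=O)C1=O | intermediate
22 | lithium acetylide of (3R)-3-ethynyl-5-methoxy-7-(methoxymethoxy)-6-(3-methylbut-2-en-1-yl)-3,4-dihydro-2H-chromene | COc1c(CC=C(C)C)c(OCOC)cc2c1C[C@H](C#[C-])CO2.[Li+] | intermediate
23 | 3-tert-butoxy-4-hydroxy-4-{[(3R)-5-methoxy-7-(methoxymethoxy)-6-(3-methylbut-2-en-1-yl)-3,4-dihydro-2H-chromen-3-yl]ethynyl}-2-(3-methylbut-2-en-1-yl)cyclobut-2-en-1-one (both epimers at the carbinol carbon) | COc1c(CC=C(C)C)c(OCOC)cc2c1C[C@H](C#CC3(O)C(OC(C)(C)C)=C(CC=C(C)C)C3=O)CO2 | intermediate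
24 | 2-tert-butoxy-5-[(3R)-5-methoxy-7-(methoxymethoxy)-6-(3-methylbut-2-en-1-yl)-3,4-dihydro-2H-chromen-3-yl]-3-(3-methylbut-2-en-1-yl)cyclohexa-2,5-diene-1,4-dione | COc1c(CC=C(C)C)c(OCOC)cc2c1C[C@H](C1=CC(=O)C(OC(C)(C)C)=C(CC=C(C)C)C1=O)CO2 | intermediate
25 | 2-hydroxy-5-[(3R)-7-hydroxy-5-methoxy-6-(3-methylbut-2-en-1-yl)-3,4-dihydro-2H-chromen-3-yl]-3-(3-methylbut-2-en-1-yl)cyclohexa-2,5-diene-1,4-dione | COc1c(CC=C(C)C)c(O)cc2c1C[C@H](C1=CC(=O)C(O)=C(CC=C(C)C)C1=O)CO2 | target

Total step count: 17. Longest linear sequence: 14 steps (steps 1, 2, 4 to 12 and 15 to 17, from 5-bromoresorcinol).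

Steps most likely to fail

Step 10. The catalyst may discriminate poorly between the two enantiotopic hydroxymethyl arms, or oxidative addition of the electron-rich, ortho-substituted aryl bromide may be slow and leave the diol unconverted. The fallback sets the stereocentre enzymatically and closes the ring with an achiral catalyst. It sets out from 14: lipase-catalysed monoacetylation with vinyl acetate (or, if the enzyme prefers the other arm, lipase hydrolysis of the diacetate) should give the monoacetate (2R)-3-hydroxy-2-{[2-bromo-6-methoxy-4-(methoxymethoxy)-5-(3-methylbut-2-en-1-yl)phenyl]methyl}propyl acetate F1. Silylation of the free hydroxyl (iPr3SiCl, imidazole, DMF) gives the silyl ether acetate F2, and K2CO3 in MeOH removes the acetate to give the mono-silylated alcohol F3. This order avoids exposing a monoacetate to base, where acyl migration between the arms would erase the selectivity. Ring closure with CuI, 1,10-phenanthroline and Cs2CO3 in PhMe at 100 °C gives the silyl-protected chroman F4, and Bu4NF in THF returns to the route at 15.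

Step 17. While the slower acetal cleavage is completed, a prenyl group may close onto its neighbouring hydroxyl, or formaldehyde-derived electrophiles may attack the electron-rich C8 position. The fallback removes the acetal before the quinone exists. It sets out from 17: HCl in MeOH at rt should give the phenol (3R)-3-(2,2-dibromoethenyl)-5-methoxy-6-(3-methylbut-2-en-1-yl)-3,4-dihydro-2H-chromen-7-ol F5. Treatment with n-BuLi (3.05 equiv, THF, −78 °C) generates the dilithium phenoxide acetylide F6, which is added to 21 to give the phenolic cyclobutenone adduct F7. Thermolysis in PhMe at 110 °C gives the phenolic tert-butoxyquinone F8. A brief treatment with cold TFA/CH2Cl2, now needed only for the fast tert-butyl cleavage, returns to the route at 25.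

Step 4. The tertiary ether may be re-ionised by palladium and equilibrate to the linear prenyl ether, or the hydrogen-bonded phenoxide may be alkylated too slowly. The fallback builds the tertiary ether without a π-allyl intermediate. It sets out from 4: copper-catalysed O-propargylation with 3-chloro-3-methylbut-1-yne (CuCl2·2H2O cat., DBU, MeCN, 0 °C) should give the propargyl ether 2-bromo-4-(methoxymethoxy)-6-[(2-methylbut-3-yn-2-yl)oxy]benzaldehyde F9. Semihydrogenation (H2, Lindlar catalyst, that is Pd/CaCO3 poisoned with Pb(OAc)2, quinoline, EtOAc) returns to the route at 8.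

Further compounds
F1 | step 10 | (2R)-3-hydroxy-2-{[2-bromo-6-methoxy-4-(methoxymethoxy)-5-(3-methylbut-2-en-1-yl)phenyl]methyl}propyl acetate | COc1c(CC=C(C)C)c(OCOC)cc(Br)c1C[C@H](CO)COC(C)=O
F2 | step 10 | (2S)-2-{[2-bromo-6-methoxy-4-(methoxymethoxy)-5-(3-methylbut-2-en-1-yl)phenyl]methyl}-3-{[tri(propan-2-yl)silyl]oxy}propyl acetate | COc1c(CC=C(C)C)c(OCOC)cc(Br)c1C[C@H](CO[Si](C(C)C)(C(C)C)C(C)C)COC(C)=O
F3 | step 10 | (2S)-2-{[2-bromo-6-methoxy-4-(methoxymethoxy)-5-(3-methylbut-2-en-1-yl)phenyl]methyl}-3-{[tri(propan-2-yl)silyl]oxy}propan-1-ol | COc1c(CC=C(C)C)c(OCOC)cc(Br)c1C[C@H](CO[Si](C(C)C)(C(C)C)C(C)C)CO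
F4 | step 10 | {[(3S)-5-methoxy-7-(methoxymethoxy)-6-(3-methylbut-2-en-1-yl)-3,4-dihydro-2H-chromen-3-yl]methoxy}tri(propan-2-yl)silane | COc1c(CC=C(C)C)c(OCOC)cc2c1C[C@H](CO[Si](C(C)C)(C(C)C)C(C)C)CO2
F5 | step 17 | (3R)-3-(2,2-dibromoethenyl)-5-methoxy-6-(3-methylbut-2-en-1-yl)-3,4-dihydro-2H-chromen-7-ol | COc1c(CC=C(C)C)c(O)cc2c1C[C@H](C=C(Br)Br)CO2
F6 | step 17 | dilithium salt (phenoxide and acetylide) of (3R)-3-ethynyl-5-methoxy-6-(3-methylbut-2-en-1-yl)-3,4-dihydro-2H-chromen-7-ol | COc1c(CC=C(C)C)c([O-])cc2c1C[C@H](C#[C-])CO2.[Li+].[Li+]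
F7 | step 17 | 3-tert-butoxy-4-hydroxy-4-{[(3R)-7-hydroxy-5-methoxy-6-(3-methylbut-2-en-1-yl)-3,4-dihydro-2H-chromen-3-yl]ethynyl}-2-(3-methylbut-2-en-1-yl)cyclobut-2-en-1-one | COc1c(CC=C(C)C)c(O)cc2c1C[C@H](C#CC3(O)C(OC(C)(C)C)=C(CC=C(C)C)C3=O)CO2
F8 | step 17 | 2-tert-butoxy-5-[(3R)-7-hydroxy-5-methoxy-6-(3-methylbut-2-en-1-yl)-3,4-dihydro-2H-chromen-3-yl]-3-(3-methylbut-2-en-1-yl)cyclohexa-2,5-diene-1,4-dione | COc1c(CC=C(C)C)c(O)cc2c1C[C@H](C1=CC(=O)C(OC(C)(C)C)=C(CC=C(C)C)C1=O)CO2
F9 | step 4 | 2-bromo-4-(methoxymethoxy)-6-[(2-methylbut-3-yn-2-yl)oxy]benzaldehyde | COCOc1cc(OC(C)(C)C#C)c(C=O)c(Br)c1
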